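**Retrosynthetic overview**

1. Target 10 is an isoflavone in which C8a of ring A, the carbon bonded to the ring oxygen O1, lies para to the free C6–OH. The route rests on this para relationship: O1–C8a is cut last, as an anodic C–H/O–H coupling of the open-chain enol 8, in which that carbon still bears hydrogen.
2. 8 comes from the phenolic deoxybenzoin 5 by Claisen C-formylation with ethyl formate 6, which supplies C2 of the chromone.
3. 5 comes from acetophenone 1 by O-benzylation, palladium-catalysed α-arylation with bromoarene 3 (the C3–aryl bond) and hydrogenolysis. The benzyl group is removed before formylation so that H2/Pd never meets the reducible hydroxymethylene ketone.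
4. Rings A and B come from the starting materials; ring C (the pyranone) is the only ring formed, in the last step.

Key step: step 5

Assumption: 8 is drawn as its Z-enol; it will exist as a tautomeric mixture with the keto-aldehyde and the E-enol, and these are treated as one compound.

**Step 1**
Reactants: 1 1-(3-hydroxy-4-methoxyphenyl)ethan-1-one
Product: 2 1-[3-(benzyloxy)-4-methoxyphenyl]ethan-1-one
Conditions: BnBr, K2CO3, DMF, 60 °C
Reagents that add atoms: benzyl bromide, BrCc1ccccc1
Why: Williamson ether synthesis; K2CO3 ionises only the phenol, so the phenoxide is benzylated and the methyl ketone is left untouched.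

**Step 2**
Reactants: 2 1-[3-(benzyloxy)-4-methoxyphenyl]ethan-1-one; 3 5-bromo-1,2,3-trimethoxybenzene
Product: 4 1-[3-(benzyloxy)-4-methoxyphenyl]-2-(3,4,5-trimethoxyphenyl)ethan-1-one
Conditions: Pd2(dba)3 (1 mol%), Xantphos (2.4 mol%), NaOtBu (2.2 equiv), 2 in slight excess, THF, 70 °C; aq. NH4Cl
Reagents that add atoms: none
Why: Buchwald–Hartwig-type α-arylation of a methyl aryl ketone (oxidative addition of 3 to zerovalent palladium, enolate binding, reductive elimination); the wide-bite-angle ligand and the excess of ketone should hold the reaction at monoarylation, and the benzyl ether is inert.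

**Step 3**
Reactants: 4 1-[3-(benzyloxy)-4-methoxyphenyl]-2-(3,4,5-trimethoxyphenyl)ethan-1-one
Product: 5 1-(3-hydroxy-4-methoxyphenyl)-2-(3,4,5-trimethoxyphenyl)ethan-1-one
Conditions: H2 (1 atm), 10% Pd/C, EtOAc–EtOH, rt
Reagents that add atoms: none
Why: Hydrogenolysis of the benzyl aryl ether is much faster than reduction of the electron-rich aryl ketone under these mild conditions, and at this stage no enol double bond or formyl group is present to be reduced.

**Step 4**
Reactants: 5 1-(3-hydroxy-4-methoxyphenyl)-2-(3,4,5-trimethoxyphenyl)ethan-1-one; 6 ethyl formate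
Product: 8 (Z)-3-hydroxy-1-(3-hydroxy-4-methoxyphenyl)-2-(3,4,5-trimethoxyphenyl)prop-2-en-1-one, via disodium enolate phenoxide salt 7 (not isolated)
Conditions: NaH (3.5 equiv), HCO2Et (5 equiv), THF, 0 °C to rt; cold 1 M HCl to pH 3
Reagents that add atoms: none
Why: Crossed Claisen condensation (C-formylation of the deoxybenzoin enolate, as in the classical formate route to isoflavones), driven by formation of the stabilised β-ketoaldehyde enolate; excess base covers the phenol, and any phenyl formate formed is cleaved on work-up.

**Step 5**
Reactants: 8 (Z)-3-hydroxy-1-(3-hydroxy-4-methoxyphenyl)-2-(3,4,5-trimethoxyphenyl)prop-2-en-1-one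
Product: 10 6-hydroxy-7-methoxy-3-(3,4,5-trimethoxyphenyl)-4H-chromen-4-one (target), via 8aH-dienone tautomer 9 (not isolated)
Conditions: undivided cell, graphite anode, Pt cathode, 2,6-lutidine (2.5 equiv), nBu4NPF6 (0.1 M), HFIP, substrate 5 mM, controlled potential at the first anodic wave to ca. 2 F/mol, rt; dilute aq. HCl work-up
Reagents that add atoms: none
Why: Proposed new method: ring A of 8 should lose two electrons and its phenolic proton (to lutidine) to give an HFIP-stabilised phenoxonium ion with positive charge ortho and para to the oxygen; the enol oxygen, once lutidine and HFIP have opened its internal O–H···O=C hydrogen bond so that rotation about the C1–C2 bond of the propenone can bring it next to ring A, adds to the para carbon (C6′ of 8, C8a of the product) to give dienone 9, and loss of the C8a proton rearomatises ring A while the protons are reduced to H2 at the cathode. The closest known reaction types are the oxidative cyclisation of 2,3′-dihydroxybenzophenones to hydroxyxanthones (the same pyranone O–C bond made para to a phenolic hydroxyl, but by a phenoxide oxygen and a chemical one-electron oxidant), the anodic dehydrogenative lactonisation of biaryl-2-carboxylic acids, and the para-substitution of phenols by oxygen nucleophiles at an anode or with trivalent iodine reagents; the enol oxygen of a 2-aryl-3-oxopropanal has not been shown in this role. Ring C closes by a six-membered attack of oxygen on the cationic sp2 carbon C8a (formally 6-exo-trig with respect to the C8–C8a double bond of the quinoid cation), and the array O1–C2–C3–C4–C4a–C8a can be planar and strain-free. No stereocentre is set, because the sp3 carbon C8a of 9 is flattened again on tautomerisation. The step needs oxidation of ring A in preference to the trimethoxyphenyl ring B, which the ionisable phenolic O–H (proton-coupled oxidation with the base) and the controlled potential should secure, and it needs C–O closure at the carbon para to the hydroxyl and not at the ortho carbon between the acyl and hydroxyl groups, which the less crowded position and the more stable cross-conjugated dienone favour. Attack of a ring B carbon on ring A (biaryl coupling) is the main competing closure; it should be disfavoured once the internal hydrogen bond, which would hold rings A and B cis, is opened, while high dilution limits dimerisation and stopping near 2 F/mol limits over-oxidation of the product phenol.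

**Compound list**

1 | 1-(3-hydroxy-4-methoxyphenyl)ethan-1-one (3′-hydroxy-4′-methoxyacetophenone) | CC(=O)c1ccc(OC)c(O)c1 | starting material
2 | 1-[3-(benzyloxy)-4-methoxyphenyl]ethan-1-one | CC(=O)c1ccc(OC)c(OCc2ccccc2)c1 | intermediate
3 | 5-bromo-1,2,3-trimethoxybenzene | COc1cc(Br)cc(OC)c1OC | starting material
4 | 1-[3-(benzyloxy)-4-methoxyphenyl]-2-(3,4,5-trimethoxyphenyl)ethan-1-one | COc1ccc(C(=O)Cc2cc(OC)c(OC)c(OC)c2)cc1OCc1ccccc1 | intermediate
5 | 1-(3-hydroxy-4-methoxyphenyl)-2-(3,4,5-trimethoxyphenyl)ethan-1-one | COc1ccc(C(=O)Cc2cc(OC)c(OC)c(OC)c2)cc1O | intermediate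
6 | ethyl formate | CCOC=O | starting material
7 | disodium (Z)-3-(4-methoxy-3-oxidophenyl)-3-oxo-2-(3,4,5-trimethoxyphenyl)prop-1-en-1-olate | [Na+].[Na+].[O-]/C=C(\C(=O)c1ccc(OC)c([O-])c1)c1cc(OC)c(OC)c(OC)c1 | intermediate (not isolated)
8 | (Z)-3-hydroxy-1-(3-hydroxy-4-methoxyphenyl)-2-(3,4,5-trimethoxyphenyl)prop-2-en-1-one | O/C=C(\C(=O)c1ccc(OC)c(O)c1)c1cc(OC)c(OC)c(OC)c1 | intermediate
9 | 7-methoxy-3-(3,4,5-trimethoxyphenyl)-8aH-chromene-4,6-dione (racemic at C8a, transient) | COC1=CC2OC=C(c3cc(OC)c(OC)c(OC)c3)C(=O)C2=CC1=O | intermediate (not isolated)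
10 | 6-hydroxy-7-methoxy-3-(3,4,5-trimethoxyphenyl)-4H-chromen-4-one | COc1cc2occ(-c3cc(OC)c(OC)c(OC)c3)c(=O)c2cc1O | target

**Step count**

Total steps: 5. Longest linear sequence: 5 steps (1 → 2 → 4 → 5 → 8 → 10).

**Steps most likely to fail**

Step 5 (proposed new method). Several processes may take over:
- closure through a carbon of ring B onto oxidised ring A (dehydrogenative biaryl coupling);
- removal of the first electron from ring B or from the enol, followed by closure of an enol oxygen onto ring B;
- intermolecular phenol coupling;
- further oxidation of the product phenol.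

The fallback uses known chemistry and introduces the oxygen para to the hydroxyl before ring C is closed. It sets out from 5. Elbs persulfate oxidation (K2S2O8, aq. NaOH, 0–20 °C) should place a sulfate on the carbon para to the phenoxide and give potassium 4-hydroxy-5-methoxy-2-[(3,4,5-trimethoxyphenyl)acetyl]phenyl sulfate F1. Acid hydrolysis (aq. HCl, Na2SO3, 80 °C) should then give 1-(2,5-dihydroxy-4-methoxyphenyl)-2-(3,4,5-trimethoxyphenyl)ethan-1-one F2. The established one-carbon ring closure of 2-hydroxydeoxybenzoins (BF3·OEt2, DMF, MeSO2Cl, 70 °C), which tolerates free phenols, should close ring C through the hydroxyl ortho to the ketone. The fallback comes back to the route at 10.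

Step 4. The formyl group may be lost again by retro-Claisen cleavage during basic work-up, or formylation may stall because the phenoxide consumes the reagent. The fallback replaces the base-mediated Claisen condensation by aminomethylenation under neutral conditions. It sets out from 5. Heating with tert-butoxybis(dimethylamino)methane (toluene, 90 °C), which does not methylate the phenol, should give (E)-3-(dimethylamino)-1-(3-hydroxy-4-methoxyphenyl)-2-(3,4,5-trimethoxyphenyl)prop-2-en-1-one F3. Hydrolysis of this vinylogous amide (1 M HCl, THF, 40 °C) should release the hydroxymethylene ketone. The fallback comes back at 8.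

Step 2. A second arylation at the more acidic methylene of the product, aldol self-condensation of the methyl ketone, or slow oxidative addition of the electron-rich bromide may erode the coupling. The fallback forms the C–aryl bond by a 1,2-aryl shift instead of a cross-coupling and replaces steps 2 to 4. It sets out from 2.
- Claisen–Schmidt condensation with 3,4,5-trimethoxybenzaldehyde (KOH, EtOH, rt) should give (E)-1-[3-(benzyloxy)-4-methoxyphenyl]-3-(3,4,5-trimethoxyphenyl)prop-2-en-1-one F4.
- Oxidative rearrangement of the chalcone (Tl(NO3)3·3H2O, or PhI(OAc)2 with p-TsOH, in MeOH–HC(OMe)3) should move the trimethoxyphenyl group to the α-carbon and give 1-[3-(benzyloxy)-4-methoxyphenyl]-3,3-dimethoxy-2-(3,4,5-trimethoxyphenyl)propan-1-one F5.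
- Hydrogenolysis (H2, Pd/C, EtOAc), safe here because the aldehyde is masked as its acetal, should give 1-(3-hydroxy-4-methoxyphenyl)-3,3-dimethoxy-2-(3,4,5-trimethoxyphenyl)propan-1-one F6.
- Mild acid hydrolysis (aq. HCl, THF, rt) should unmask the formyl group.

The fallback comes back at 8.

**Further compounds**

F1 | step 5 | potassium 4-hydroxy-5-methoxy-2-[(3,4,5-trimethoxyphenyl)acetyl]phenyl sulfate | [K+].COc1cc(OS(=O)(=O)[O-])c(C(=O)Cc2cc(OC)c(OC)c(OC)c2)cc1O
F2 | step 5 | 1-(2,5-dihydroxy-4-methoxyphenyl)-2-(3,4,5-trimethoxyphenyl)ethan-1-one | COc1cc(O)c(C(=O)Cc2cc(OC)c(OC)c(OC)c2)cc1O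
F3 | step 4 | (E)-3-(dimethylamino)-1-(3-hydroxy-4-methoxyphenyl)-2-(3,4,5-trimethoxyphenyl)prop-2-en-1-one | CN(C)/C=C(/C(=O)c1ccc(OC)c(O)c1)c1cc(OC)c(OC)c(OC)c1
F4 | step 2 | (E)-1-[3-(benzyloxy)-4-methoxyphenyl]-3-(3,4,5-trimethoxyphenyl)prop-2-en-1-one | COc1ccc(C(=O)/C=C/c2cc(OC)c(OC)c(OC)c2)cc1OCc1ccccc1
F5 | step 2 | 1-[3-(benzyloxy)-4-methoxyphenyl]-3,3-dimethoxy-2-(3,4,5-trimethoxyphenyl)propan-1-one (racemic) | COc1ccc(C(=O)C(C(OC)OC)c2cc(OC)c(OC)c(OC)c2)cc1OCc1ccccc1
F6 | step 2 | 1-(3-hydroxy-4-methoxyphenyl)-3,3-dimethoxy-2-(3,4,5-trimethoxyphenyl)propan-1-one (racemic) | COc1ccc(C(=O)C(C(OC)OC)c2cc(OC)c(OC)c(OC)c2)cc1O
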